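1. The leftover to watch is coupling partner. Each coupling takes one coupling partner, and one substrate can take 3, so the full demand is 3 c(substrate). The ratio of c(coupling partner) to that demand is the supply ratio, which for summer is 2.47. Under one, coupling partner is the limiting reagent for the full tris adduct.

| setting | Wednesday's | Monday's | summer | winter | midnight | dusk | noon |
|---|---|---|---|---|---|---|---|
| substrate | 0.0046 M | 0.069 M | 0.0050 M | 0.010 M | 0.020 M | 0.040 M | 0.080 M |
| coupling partner | 0.037 M | 0.037 M | 0.0370 M | 0.0370 M | 0.0370 M | 0.0370 M | 0.0370 M |
| remark | run made earlier | run made earlier |  |  |  |  |  |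
| time |  |  | 2.0 h | 2.0 h | 2.0 h | 2.0 h | 2.0 h |

| run | time / min | double product / % |
|---|---|---|
| Wednesday's | 10.0 | 29.7 |
| Wednesday's | 30.0 | 11.2 |
| Wednesday's | 60.0 | 4.2 |
| Wednesday's | 80.0 | 2.7 |
| Wednesday's | 120 | 1.8 |
| Monday's | 10.0 | 7.9 |
| Monday's | 30.0 | 4.7 |
| Monday's | 60.0 | 2.5 |
| Monday's | 80.0 | 3.9 |
| Monday's | 120 | 2.8 |

(each reading ± 1 percentage point)

- steps that have been proposed: double product <-> isomer of the product; coupling partner + double product -> tris adduct + by-product; coupling partner + single product -> double product + by-product; substrate + coupling partner -> single product + by-product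
- "hardly changes" means that all values lie within two and a half points (for a concentration: within two and a half percent of the largest)

- [double product] at the end for summer, winter, midnight, dusk, noon, in this order
- how that number moves from the first to the last of them (falls, then rises / falls all the way / rises, then falls / hardly changes / rises all the way)

2. Wednesday's ratio is 2.68, and its double product falls from 29.7% to 1.8%, a reading of 8.28 × 10⁻⁵ M.

3. Monday's ratio is 0.179. Its late readings, 2.5%, 3.9% and 2.8%, show no trend beyond the scatter of 1 percentage point. The last is a reading of 0.00193 M.

4. My reckoning: the ratio passes one at c(substrate) = 0.0123 M, between winter (1.23) and midnight (0.617). Summer's ratio lies near Wednesday's, so its double product should lie near 8.28 × 10⁻⁵ M. Noon's ratio, 0.154, lies near Monday's, so its double product should lie near 0.00193 M. Full conversion to tris adduct leaves summer 59.5% of its coupling partner. This gives the two ends and a rise between them, but no top.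

5. The forecast reads 1.000 × 10⁻⁴ M, 9.000 × 10⁻⁴ M, 0.0031 M, 0.0033 M, 0.0021 M, shape rises, then falls, on the ground that “Dilute substrate (summer) leaves excess partner, so double is drained to tris”.

6. The flasks give 9.36 × 10⁻⁵ M, 5.77 × 10⁻⁴ M, 0.00317 M, 0.00327 M, 0.00259 M, shape rises, then falls. The forecast's shape agrees, while its winter value stands at 1.56 times the flask's.

    double product ⇌ isomer of the product (K = 2.30, k = 0.00120 s⁻¹)
    coupling partner + double product → tris adduct + by-product (k = 0.0580 M⁻¹ s⁻¹)
    coupling partner + single product → double product + by-product (k = 0.180 M⁻¹ s⁻¹)
    substrate + coupling partner → single product + by-product (k = 0.0860 M⁻¹ s⁻¹)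

Summer, at a ratio of 2.47, ends with 60.8% of its coupling partner, on the way to the reckoned 59.5%, and its double product, with a half-life of 0.15 h by the step to tris adduct, short against the 2.0 h of the run, stands at 1.87% of the substrate charged. Noon, at a ratio of 0.154, ends with 0% of its coupling partner, and after 20.0 h its double product still stands at 3.24%.

The numbers in the tables come from a simulation for substances that don't exist, and the scatter is random.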